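Molar was the unit asked for, and percent hid the comparison, because summer's percentages divide by a larger charge.

common to all: starting material 0.50 M
- autumn: other conformer 0.012 M; run made earlier
- summer: other conformer 0.18 M; run made earlier
- maple: other conformer 0.0150 M; time 2.5 h
- birch: other conformer 0.0300 M; time 2.5 h
- ash: other conformer 0.0600 M; time 2.5 h
- cedar: other conformer 0.120 M; time 2.5 h
- elm: other conformer 0.250 M; time 2.5 h

| run | time / min | target / % |
|---|---|---|
| autumn | 8.00 | 15.7 |
| autumn | 12.0 | 22.2 |
| autumn | 20.0 | 26.9 |
| autumn | 30.0 | 27.9 |
| autumn | 50.0 | 26.3 |
| autumn | 60.0 | 24.8 |
| autumn | 120 | 11.1 |
| summer | 15.0 | 18.0 |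
| summer | 30.0 | 19.9 |
| summer | 50.0 | 18.9 |
| summer | 60.0 | 17.7 |
| summer | 80.0 | 13.3 |
| summer | 90.0 | 13.5 |
| summer | 120 | 9.6 |

(standard deviation of a reading: 1 percentage point)

- percentages count the starting material that a species holds: one side product counts as two
- the numbers in the tables scatter with a standard deviation of 1 percentage point
- reactions considered so far: starting material -> target; other conformer -> isomer of the product; third conformer -> third product; starting material + target -> side product; target -> over-reaction product; other conformer <-> third conformer; starting material <-> other conformer
- "hardly changes" means that all values lie within two and a half points (for a concentration: within two and a half percent of the largest)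

* [target] at the end for maple, birch, ash, cedar, elm, in this order
* how that number moves from the first to the last of them (falls all the way / rises all the way / hardly changes / falls, then rises / rises, then falls)

I took the given numbers in turn. Summer held 15.0 times autumn's other conformer, yet c(target), the percentage times the whole charge, read 0.143 M in autumn against 0.135 M in summer at 30.0 min, and 0.0568 M against 0.0653 M at 120 min. Autumn stood higher first and lower later, so I read no trend with that charge. Elm's charge lay somewhat above summer's, so elm was a small step beyond the runs. The starting material matched the runs, so its effect came along in the readings.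

The time did matter, since autumn's c(target) read less at 120 min than at 30.0 min. The highest reading of each run stood at 30.0 min , which I took, within the scatter, as the crossing at which loss of target overtook its making, and the asked 2.5 h lay beyond it. Late on, autumn fell at 0.0134 min⁻¹ and summer at 0.0102 min⁻¹. Their mean, 0.0118 min⁻¹, is the tail rate, the fractional fall of c(target) per minute past the crossing. Carrying the mean of the last readings, 0.0611 M, forward 30.0 min, I reckoned 0.0429 M for each flask; the two run rates separately give 0.0409 M and 0.0450 M.

The forecast, a little lower, gave 0.042 M at each point, hardly changes, since “the curves coincide”.

    starting material → target (k = 0.0300 min⁻¹)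
    other conformer → isomer of the product (k = 0.0370 min⁻¹)
    third conformer → third product (k = 0.740 min⁻¹)
    starting material + target → side product (k = 0.0910 M⁻¹ min⁻¹)
    target → over-reaction product (k = 0.0150 min⁻¹)
    other conformer ⇌ third conformer (K = 1.40, k = 0.0270 min⁻¹)
    starting material ⇌ other conformer (K = 0.970, k = 0.00100 min⁻¹)

The flasks gave 0.0405 M, 0.0405 M, 0.0406 M, 0.0406 M and 0.0408 M: hardly changes. In maple at 2.50 h, target was being made at 0.0640 of the rate of its use. From maple's 20.9% at 1.25 h, the tail rate gives 8.63% at 2.50 h, and maple held 7.87%. From ash's 19.3% at 1.25 h, it gives 7.97%, and ash held 7.25%.

The earlier runs and the new flask stem from a simulated flask for substances that don't exist, noise included.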